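**Retrosynthetic overview**
1. Labdane numbering is used (ring A = C1–C5 + C10, ring B = C5–C10, side chain C11–C16 on C9, C17 on C8, C20 on C10). Target 27 ⇐ enal 24 (C7=C8–C17HO) by 1,2-reduction, acetylation and diimide reduction of a C11=C12 alkene, which comes, with the C13 stereocentre, from a Wittig reaction of lactol 17 with ylide 21 made from (R)-monomethyl 3-methylglutarate.
2. Lactol 17 ⇐ cis-fused γ-lactone 16 ⇐ octalin imide 14 ⇐ acyclic trienimide 13. One intramolecular Diels–Alder reaction forms C8–C9 and C5–C10, closes rings A and B together and sets C5, C9 and C10 (C8 transiently).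
3. Enabling feature: ring B is a cyclohexene whose C9–C10 edge (quaternary C10 with C20, C9 bearing C11) is a latent E-trisubstituted dienophile and whose C5–C6–C7–C8 edge is a latent diene. The ring A chain C1–C2–C3–C4 is the four-carbon tether between C10 and C5. C11 at the acyl level activates the dienophile and carries the auxiliary, C17–O sits on the diene terminus, and the cycloadduct alkene C6=C7 is later moved to C7=C8 through the C17 aldehyde.
4. Trienimide 13 ⇐ 2,2-dimethylpent-4-enal (C1–C5, C18, C19) + phosphonocrotonate 2 (C6–C8, C17) + enol triflate 7 of ethyl acetoacetate (C9–C11, C20), by vinylogous HWE olefination and B-alkyl Suzuki coupling.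
5. Ring order: rings A and B together in step 8; a temporary lactone/lactol ring (C8–C9–C11–O–C17) in steps 9–10, opened again in step 13.

Key step: step 8

Remark: lactol 17 is formed and used as a mixture of C11 anomers; this centre becomes sp2 in step 13 and is left undefined.

**Step 1**
Reactants: 1 2,2-dimethylpent-4-enal; 2 ethyl (2E)-4-(diethoxyphosphoryl)but-2-enoate (triethyl 4-phosphonocrotonate)
Product: 3 ethyl (2E,4E)-6,6-dimethylnona-2,4,8-trienoate
Conditions: LiOH·H2O, 4 Å molecular sieves, THF, reflux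
Reagents that add atoms: none
Why: Vinylogous Horner–Wadsworth–Emmons olefination of a non-enolisable aldehyde should give the E,E-dienoate under thermodynamic control.

**Step 2**
Reactants: 3 ethyl (2E,4E)-6,6-dimethylnona-2,4,8-trienoate
Product: 4 (2E,4E)-6,6-dimethylnona-2,4,8-trien-1-ol
Conditions: iBu2AlH (2.2 equiv), CH2Cl2, −78 °C to 0 °C
Reagents that add atoms: none
Why: Aluminium hydride 1,2-reduction of a conjugated ester should give the dienol without touching the alkenes.

**Step 3**
Reactants: 4 (2E,4E)-6,6-dimethylnona-2,4,8-trien-1-ol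
Product: 5 [(2E,4E)-6,6-dimethylnona-2,4,8-trien-1-yl]oxy(triisopropyl)silane
Conditions: iPr3SiCl, imidazole, DMF, rt
Reagents that add atoms: chlorotri(propan-2-yl)silane, CC(C)[Si](Cl)(C(C)C)C(C)C
Why: Silylation of a primary alcohol gives a bulky ether that should resist hydroxide and Lewis acid and be cleaved by fluoride.

**Step 4**
Reactants: 6 ethyl acetoacetate
Product: 7 ethyl (2E)-3-{[(trifluoromethyl)sulfonyl]oxy}but-2-enoate
Conditions: Tf2O, aqueous Me4NOH, hexane, 5 °C to rt
Reagents that add atoms: trifluoromethanesulfonic anhydride, O=S(=O)(OS(=O)(=O)C(F)(F)F)C(F)(F)F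
Why: O-Triflation of the β-keto ester enolate paired with a non-chelating tetramethylammonium cation should place the triflate trans to the ester, the E enol triflate needed for a dienophile with C20 cis to C11.

**Step 5**
Reactants: 5 [(2E,4E)-6,6-dimethylnona-2,4,8-trien-1-yl]oxy(triisopropyl)silane; 7 ethyl (2E)-3-{[(trifluoromethyl)sulfonyl]oxy}but-2-enoate
Product: 9 ethyl (2E,8E,10E)-3,7,7-trimethyl-12-(triisopropylsilyloxy)dodeca-2,8,10-trienoate, via B-alkyl-9-BBN borane 8 (not isolated)
Conditions: 9-BBN, THF, 0 °C to rt; then 7, PdCl2(dppf) (5 mol %), aqueous K3PO4, DMF, rt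
Reagents that add atoms: none
Why: 9-BBN should hydroborate only the monosubstituted alkene (boron at C1), and the B-alkyl Suzuki–Miyaura coupling proceeds with retention at the enol triflate carbon, giving the E C9=C10 alkene with the chain trans to the ester.

**Step 6**
Reactants: 9 ethyl (2E,8E,10E)-3,7,7-trimethyl-12-(triisopropylsilyloxy)dodeca-2,8,10-trienoate
Product: 10 (2E,8E,10E)-3,7,7-trimethyl-12-(triisopropylsilyloxy)dodeca-2,8,10-trienoic acid
Conditions: LiOH, THF/MeOH/H2O, 50 °C; then 1 M HCl
Reagents that add atoms: lithium hydroxide, [Li+].[OH-]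
Why: Saponification of the ethyl ester, with the triisopropylsilyl ether and the diene expected to survive hydroxide.

**Step 7**
Reactants: 10 (2E,8E,10E)-3,7,7-trimethyl-12-(triisopropylsilyloxy)dodeca-2,8,10-trienoic acid; 11 (4R)-4-benzyl-1,3-oxazolidin-2-one
Product: 13 (4R)-4-benzyl-3-[(2E,8E,10E)-3,7,7-trimethyl-12-(triisopropylsilyloxy)dodeca-2,8,10-trienoyl]-1,3-oxazolidin-2-one, via mixed pivalic anhydride 12 (not isolated)
Conditions: PivCl, Et3N, THF, −20 °C; then LiCl, 11, −20 °C to rt
Reagents that add atoms: none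
Why: Mixed-anhydride N-acylation of the oxazolidinone (LiCl/Et3N) avoids an acid chloride and so should not scramble the trisubstituted alkene through a vinylketene.

**Step 8**
Reactants: 13 (4R)-4-benzyl-3-[(2E,8E,10E)-3,7,7-trimethyl-12-(triisopropylsilyloxy)dodeca-2,8,10-trienoyl]-1,3-oxazolidin-2-one
Product: 14 (4R)-4-benzyl-3-{[2-(triisopropylsilyloxymethyl)-5,5,8a-trimethyl-1,2,4a,5,6,7,8,8a-octahydronaphthalen-1-yl]carbonyl}-1,3-oxazolidin-2-one (trans-fused; C9 acyl, C8 CH2OSi and C10 methyl mutually cis; C5–H trans to the C10 methyl; C6=C7)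
Conditions: Me2AlCl (1.8 equiv), CH2Cl2, −30 °C to 0 °C
Reagents that add atoms: none
Why: Me2AlCl should form a cationic aluminium chelate of the two imide carbonyls, which locks the enoyl unit s-cis and lowers its LUMO so that the tethered diene adds in a concerted, asynchronous [4+2] cycloaddition; the closest known reaction type is the oxazolidinone-controlled, dialkylaluminium chloride-promoted intramolecular Diels–Alder reaction of 2,8,10-trienimides to trans-fused octalins. Ring B is closed as the new cyclohexene (diene C5=C6–C7=C8 plus dienophile C9=C10, bonds C8–C9 and C5–C10), and ring A is closed at the same time as the six-membered ring spanned by the tether C1–C4 between C10 and C5 (type 1, 1,7,9-decatriene mode). The cis relation of the C10 methyl and the C9 acyl group follows from the E dienophile (suprafacial addition); the trans ring fusion (C5–H anti to the C10 methyl) and the C8 configuration (CH2OSi cis to the C9 acyl) follow from the endo transition state of the E,E-diene, in which the chelated acyl group lies under the diene. Absolute configuration comes from the (R)-benzyl group, which shields the Si face of C9 so that the diene adds to the C9 Re face, anti to benzyl. The step needs endo over exo selectivity and one π-face: the rigid chelate secures both, while the C4 gem-dimethyl group favours the reactive coiled conformer at the cost of a developing 1,3-diaxial methyl/methyl contact.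

**Step 9**
Reactants: 14 octalin imide
Product: 16 tricyclic γ-lactone (C11 carbonyl on C9, O–C17H2 on C8, cis-fused to ring B; C6=C7; trans-decalin), via hydroxy imide 15 (not isolated)
Conditions: Bu4NF, THF, 0 °C to rt
Reagents that add atoms: none
Why: Fluoride desilylation frees the C17 alkoxide, which is cis to the C9 acyl group and should close the γ-lactone by acyl transfer, releasing the oxazolidinone (auxiliary removal by lactonisation).

**Step 10**
Reactants: 16 tricyclic γ-lactone
Product: 17 tricyclic lactol (C11 hemiacetal, anomer mixture)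
Conditions: iBu2AlH (1.1 equiv), CH2Cl2, −78 °C
Reagents that add atoms: none
Why: Partial reduction of a γ-lactone should stop at the lactol because the tetrahedral aluminium alkoxide is stable at −78 °C.

**Step 11**
Reactants: 18 (3R)-5-methoxy-3-methyl-5-oxopentanoic acid [(R)-monomethyl 3-methylglutarate]
Product: 19 methyl (3S)-4-iodo-3-methylbutanoate
Conditions: PhI(OAc)2, I2, benzene, hν, reflux
Reagents that add atoms: iodine, [I][I]
Why: Radical iododecarboxylation (Suárez variant of the Hunsdiecker reaction) replaces CO2H by iodine at a primary carbon; the stereocentre is one carbon away from the radical and is untouched.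

**Step 12**
Reactants: 19 methyl (3S)-4-iodo-3-methylbutanoate
Product: 20 [(2S)-4-methoxy-2-methyl-4-oxobutyl]triphenylphosphonium iodide
Conditions: PPh3, MeCN, reflux
Reagents that add atoms: triphenylphosphine, c1ccc(cc1)P(c1ccccc1)c1ccccc1
Why: SN2 quaternisation of triphenylphosphine by a primary iodide.

**Step 13**
Reactants: 17 tricyclic lactol; 20 [(2S)-4-methoxy-2-methyl-4-oxobutyl]triphenylphosphonium iodide
Product: 22 methyl (3S,4Z)-5-[2-(hydroxymethyl)-5,5,8a-trimethyl-1,2,4a,5,6,7,8,8a-octahydronaphthalen-1-yl]-3-methylpent-4-enoate (ring stereocentres as in 14), via phosphonium ylide 21 (not isolated)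
Conditions: 20 (3.0 equiv), NaN(SiMe3)2 (2.9 equiv), THF, −78 °C to 0 °C; then 17, −78 °C to rt
Reagents that add atoms: none
Why: Wittig olefination of a lactol through its open hydroxy-aldehyde form with a non-stabilised ylide should give the Z C11=C12 alkene; C13 comes unchanged from 18, and C9 is protected against epimerisation because the closed cis-fused lactol is the resting state.

**Step 14**
Reactants: 22 hydroxy diene ester
Product: 24 methyl (3S,4Z)-5-[2-formyl-5,5,8a-trimethyl-1,4,4a,5,6,7,8,8a-octahydronaphthalen-1-yl]-3-methylpent-4-enoate (C7=C8 enal), via deconjugated aldehyde 23 (not isolated)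
Conditions: Dess–Martin periodinane, CH2Cl2, 0 °C to rt; then DBU, rt
Reagents that add atoms: none
Why: Dess–Martin oxidation gives the β,γ-unsaturated aldehyde and DBU should conjugate it through the C17 dienolate (protonation at C6), moving the alkene from C6=C7 to C7=C8 and removing the C8 stereocentre.

**Step 15**
Reactants: 24 C7=C8 enal
Product: 25 methyl (3S,4Z)-5-[2-(hydroxymethyl)-5,5,8a-trimethyl-1,4,4a,5,6,7,8,8a-octahydronaphthalen-1-yl]-3-methylpent-4-enoate
Conditions: NaBH4, CeCl3·7H2O, MeOH, −20 °C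
Reagents that add atoms: none
Why: Luche 1,2-reduction of the enal, to which the methyl ester and the alkenes should be inert.

**Step 16**
Reactants: 25 allylic alcohol
Product: 26 methyl (3S,4Z)-5-[2-(acetoxymethyl)-5,5,8a-trimethyl-1,4,4a,5,6,7,8,8a-octahydronaphthalen-1-yl]-3-methylpent-4-enoate
Conditions: Ac2O, pyridine, DMAP (cat.), CH2Cl2, rt
Reagents that add atoms: acetic anhydride, CC(=O)OC(C)=O
Why: DMAP-catalysed acetylation of a primary allylic alcohol.

**Step 17**
Reactants: 26 allylic acetate
Product: 27 methyl (3R)-5-[(1S,4aR,8aR)-2-(acetoxymethyl)-5,5,8a-trimethyl-1,4,4a,5,6,7,8,8a-octahydronaphthalen-1-yl]-3-methylpentanoate (CNP0149025.1)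
Conditions: 2-nitrobenzenesulfonylhydrazide (excess), Et3N, CH2Cl2, rt
Reagents that add atoms: none
Why: Diimide transfers H2 syn to the Z-disubstituted C11=C12 alkene far faster than to the trisubstituted C7=C8 alkene and cannot hydrogenolyse the allylic acetate, so the side chain should be saturated without touching ring B.

**Compound list**
1 | 2,2-dimethylpent-4-enal | C=CCC(C)(C)C=O | starting material
2 | ethyl (2E)-4-(diethoxyphosphoryl)but-2-enoate | CCOC(=O)/C=C/CP(=O)(OCC)OCC | starting material
3 | ethyl (2E,4E)-6,6-dimethylnona-2,4,8-trienoate | CCOC(=O)/C=C/C=C/C(C)(C)CC=C | intermediate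
4 | (2E,4E)-6,6-dimethylnona-2,4,8-trien-1-ol | OC/C=C/C=C/C(C)(C)CC=C | intermediate
5 | [(2E,4E)-6,6-dimethylnona-2,4,8-trien-1-yl]oxy(triisopropyl)silane | CC(C)[Si](OC/C=C/C=C/C(C)(C)CC=C)(C(C)C)C(C)C | intermediate
6 | ethyl acetoacetate | CCOC(=O)CC(C)=O | starting material
7 | ethyl (2E)-3-{[(trifluoromethyl)sulfonyl]oxy}but-2-enoate | CCOC(=O)/C=C(\C)OS(=O)(=O)C(F)(F)F | intermediate
8 | 9-[(5E,7E)-4,4-dimethyl-9-(triisopropylsilyloxy)nona-5,7-dien-1-yl]-9-borabicyclo[3.3.1]nonane (not isolated) | B1(CCCC(C)(C)/C=C/C=C/CO[Si](C(C)C)(C(C)C)C(C)C)C2CCCC1CCC2 | intermediate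
9 | ethyl (2E,8E,10E)-3,7,7-trimethyl-12-(triisopropylsilyloxy)dodeca-2,8,10-trienoate | CCOC(=O)/C=C(\C)CCCC(C)(C)/C=C/C=C/CO[Si](C(C)C)(C(C)C)C(C)C | intermediate
10 | (2E,8E,10E)-3,7,7-trimethyl-12-(triisopropylsilyloxy)dodeca-2,8,10-trienoic acid | OC(=O)/C=C(\C)CCCC(C)(C)/C=C/C=C/CO[Si](C(C)C)(C(C)C)C(C)C | intermediate
11 | (4R)-4-benzyl-1,3-oxazolidin-2-one | O=C1N[C@H](Cc2ccccc2)CO1 | starting material
12 | mixed anhydride of 10 with pivalic acid (not isolated) | CC(C)(C)C(=O)OC(=O)/C=C(\C)CCCC(C)(C)/C=C/C=C/CO[Si](C(C)C)(C(C)C)C(C)C | intermediate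
13 | (4R)-4-benzyl-3-[(2E,8E,10E)-3,7,7-trimethyl-12-(triisopropylsilyloxy)dodeca-2,8,10-trienoyl]-1,3-oxazolidin-2-one | O=C(/C=C(\C)CCCC(C)(C)/C=C/C=C/CO[Si](C(C)C)(C(C)C)C(C)C)N1[C@H](Cc2ccccc2)COC1=O | intermediate
14 | trans-fused octalin imide (C9 acyl, C8 CH2OSi, C10 methyl cis; C6=C7) | O=C([C@@H]1[C@H](CO[Si](C(C)C)(C(C)C)C(C)C)C=C[C@@H]2C(C)(C)CCC[C@@]12C)N1[C@H](Cc2ccccc2)COC1=O | intermediate
15 | hydroxy imide (14 without the silyl group; not isolated) | O=C([C@@H]1[C@H](CO)C=C[C@@H]2C(C)(C)CCC[C@@]12C)N1[C@H](Cc2ccccc2)COC1=O | intermediate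
16 | tricyclic cis-fused γ-lactone (C11=O, O–C17; C6=C7) | O=C3[C@@H]1[C@H](CO3)C=C[C@@H]2C(C)(C)CCC[C@@]12C | intermediate
17 | tricyclic lactol (C11 anomers) | OC3[C@@H]1[C@H](CO3)C=C[C@@H]2C(C)(C)CCC[C@@]12C | intermediate
18 | (3R)-5-methoxy-3-methyl-5-oxopentanoic acid | COC(=O)C[C@H](C)CC(=O)O | starting material
19 | methyl (3S)-4-iodo-3-methylbutanoate | COC(=O)C[C@H](C)C[I] | intermediate
20 | [(2S)-4-methoxy-2-methyl-4-oxobutyl]triphenylphosphonium iodide | COC(=O)C[C@H](C)C[P+](c1ccccc1)(c1ccccc1)c1ccccc1.[I-] | intermediate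
21 | methyl (3S)-3-methyl-4-(triphenylphosphoranylidene)butanoate (not isolated) | COC(=O)C[C@H](C)C=P(c1ccccc1)(c1ccccc1)c1ccccc1 | intermediate
22 | hydroxy diene ester (Z C11=C12; C6=C7; C17–OH) | COC(=O)C[C@H](C)/C=C\[C@@H]1[C@H](CO)C=C[C@@H]2C(C)(C)CCC[C@@]12C | intermediate
23 | β,γ-unsaturated C17 aldehyde (not isolated) | COC(=O)C[C@H](C)/C=C\[C@@H]1[C@H](C=O)C=C[C@@H]2C(C)(C)CCC[C@@]12C | intermediate
24 | C7=C8 enal | COC(=O)C[C@H](C)/C=C\[C@@H]1C(C=O)=CC[C@@H]2C(C)(C)CCC[C@@]12C | intermediate
25 | C17 allylic alcohol | COC(=O)C[C@H](C)/C=C\[C@@H]1C(CO)=CC[C@@H]2C(C)(C)CCC[C@@]12C | intermediate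
26 | C17 allylic acetate | COC(=O)C[C@H](C)/C=C\[C@@H]1C(COC(C)=O)=CC[C@@H]2C(C)(C)CCC[C@@]12C | intermediate
27 | methyl (3R)-5-[(1S,4aR,8aR)-2-(acetoxymethyl)-5,5,8a-trimethyl-1,4,4a,5,6,7,8,8a-octahydronaphthalen-1-yl]-3-methylpentanoate | COC(=O)C[C@H](C)CC[C@@H]1C(COC(C)=O)=CC[C@@H]2C(C)(C)CCC[C@@]12C | target

**Step count**
Total: 17 steps. Longest linear sequence: 14 steps (1, 2, 3, 5, 6, 7, 8, 9, 10, 13, 14, 15, 16, 17).

**Steps most likely to fail**

Step 8. The β,β-disubstituted enoyl imide may react too slowly under the aluminium Lewis acid, so that the diene decomposes first, or the endo preference may erode because of the developing 1,3-diaxial methyl/methyl contact, giving cis-fused material. The fallback replaces auxiliary control by iminium catalysis at the aldehyde oxidation level; it sets out from 9 and returns at 17. Ester 9 would be reduced (iBu2AlH, CH2Cl2, −78 °C) to the (2E,8E,10E)-trienol F1 and oxidised (MnO2, CH2Cl2) to the trienal F2. F2 would then undergo an organocatalytic intramolecular Diels–Alder reaction with the second-generation MacMillan imidazolidinone of (2R,5R) configuration, (2R,5R)-5-benzyl-2-tert-butyl-3-methylimidazolidin-4-one as its trifluoroacetate salt (20 mol %, MeCN/H2O, −20 °C to rt). Its benzyl group shields the C9 Si face of the E-iminium ion, so the reaction should give the trans-fused bicyclic aldehyde F3. Bu4NF then removes the silyl group and the C17 hydroxyl closes onto the C11 aldehyde to give lactol 17.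

Step 13. Opening of the hindered lactol to the hydroxy aldehyde may be slow, so that the ester-bearing ylide is lost by proton transfer and self-condensation and conversion stays low. The fallback olefinates a free aldehyde that cannot lactolise; it sets out from 14 and returns at 22. Reductive removal of the auxiliary from 14 (LiBH4, H2O, Et2O, 0 °C) would give the primary alcohol F4. Dess–Martin oxidation gives the bicyclic aldehyde F3, whose C17 oxygen is still silylated. Wittig reaction with ylide 21 at −78 °C gives the Z-alkene silyl ether F5, and Bu4NF gives 22.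

Step 5. Hydrolysis of the β-triflyloxy enoate by the aqueous base may outrun transmetalation, and protodeboronation or partial loss of alkene geometry may accompany the coupling. The fallback sets the alkene geometry by alkyne carbometalation instead; it sets out from 5 and returns at 9. Borane 8 (from 5 and 9-BBN) would be oxidised (NaOH, H2O2) to the primary alcohol F6 and converted (CBr4, PPh3) to the bromide F7. Mg in THF gives the Grignard reagent F8 and CuBr·SMe2 at −78 °C the alkylcopper reagent F9. Syn addition of F9 to commercial ethyl but-2-ynoate at −78 °C gives the alkenylcopper adduct F10, and protonation at −78 °C (chain cis to H, trans to the ester) gives 9.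

**Further compounds**
F1 | step 8 | (2E,8E,10E)-3,7,7-trimethyl-12-(triisopropylsilyloxy)dodeca-2,8,10-trien-1-ol | OC/C=C(\C)CCCC(C)(C)/C=C/C=C/CO[Si](C(C)C)(C(C)C)C(C)C
F2 | step 8 | (2E,8E,10E)-3,7,7-trimethyl-12-(triisopropylsilyloxy)dodeca-2,8,10-trienal | O=C/C=C(\C)CCCC(C)(C)/C=C/C=C/CO[Si](C(C)C)(C(C)C)C(C)C
F3 | step 8 | trans-fused octalin C11 aldehyde (C8 CH2OSi cis to CHO; C6=C7) | O=C[C@@H]1[C@H](CO[Si](C(C)C)(C(C)C)C(C)C)C=C[C@@H]2C(C)(C)CCC[C@@]12C
F4 | step 13 | trans-fused octalin C11 primary alcohol (C17 silyl ether) | OC[C@@H]1[C@H](CO[Si](C(C)C)(C(C)C)C(C)C)C=C[C@@H]2C(C)(C)CCC[C@@]12C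
F5 | step 13 | silyl ether of 22 (Z C11=C12) | COC(=O)C[C@H](C)/C=C\[C@@H]1[C@H](CO[Si](C(C)C)(C(C)C)C(C)C)C=C[C@@H]2C(C)(C)CCC[C@@]12C
F6 | step 5 | (5E,7E)-4,4-dimethyl-9-(triisopropylsilyloxy)nona-5,7-dien-1-ol | OCCCC(C)(C)/C=C/C=C/CO[Si](C(C)C)(C(C)C)C(C)C
F7 | step 5 | [(2E,4E)-9-bromo-6,6-dimethylnona-2,4-dien-1-yl]oxy(triisopropyl)silane | BrCCCC(C)(C)/C=C/C=C/CO[Si](C(C)C)(C(C)C)C(C)C
F8 | step 5 | Grignard reagent of F7 | Br[Mg]CCCC(C)(C)/C=C/C=C/CO[Si](C(C)C)(C(C)C)C(C)C
F9 | step 5 | alkylcopper reagent from F8 | [Cu]CCCC(C)(C)/C=C/C=C/CO[Si](C(C)C)(C(C)C)C(C)C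
F10 | step 5 | alkenylcopper adduct of F9 with ethyl but-2-ynoate | CCOC(=O)/C([Cu])=C(\C)CCCC(C)(C)/C=C/C=C/CO[Si](C(C)C)(C(C)C)C(C)C
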